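**Plan**

- Retrosynthetic cuts (guaiane numbering): the C8 propanoate and C11 acetate come off, and H1/H10 are removed to give the 1(10),4-dien-3-one. Its cyclopentenone (C3 ketone, C4 methyl, C4=C5), fused through C1–C5 to the seven-membered ring, is the retron of a methyl-capped alkyne (C4≡C5), the terminal C1=C2 bond of a 1,1-disubstituted allene and CO, so C1–C5, C2–C3 and C3–C4 are cut together.
- The acyclic allenyne is cut at C10–CH3 (SN2' methylation), C9–C10 (acetylide plus epoxide), the two C11–CH3 bonds (Grignard) and C6–C7 (lactone alkylation).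
- Forward: the C6–C11 chain is built on (S)-3-hydroxy-γ-butyrolactone and a dioxane is closed over O8/O11. The seven- and five-membered carbocycles then form together in one rhodium-catalysed carbonylative cycloaddition, and reduction, epimerisation and two acylations finish the synthesis.
- Stereochemistry: C8 comes from the chiral pool, C7 from trans alkylation of the lactone dianion, C10 from syn hydrogenation anti to the cis-fused dioxane, and C1 from base equilibration.

Key step: step 7

Remark: guaiane numbering is used for all intermediates (C1/C5 ring-fusion carbons, C3 carbonyl, C4 and C10 methyl-bearing, C7 bearing C11, C8 oxygenated); (S)-3-hydroxy-γ-butyrolactone is assumed to be bought as the single enantiomer.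

**Route**

Step 1
Reactants: 1 (S)-3-hydroxy-γ-butyrolactone; 2 1-bromobut-2-yne
Product: 4 (3S,4S)-3-(but-2-yn-1-yl)-4-hydroxyoxolan-2-one (trans lactone), via dilithium lactone dianion 3 (not isolated)
Conditions: LiN(iPr)2 (2.3 equiv), THF, −78 °C; then 2, DMPU, −78 → −35 °C; aq. NH4Cl
Reagents that add atoms: none
Why: Fráter–Seebach-type alkylation of the alkoxide–enolate dianion of a β-hydroxy-γ-butyrolactone: the electrophile should add to the enolate face anti to the C8 oxido group, so the but-2-ynyl group ends trans to oxygen on the ring and sets C7 (S), and the second negative charge on oxygen blocks β-elimination.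

Step 2
Reactants: 4 (3S,4S)-3-(but-2-yn-1-yl)-4-hydroxyoxolan-2-one
Product: 5 (2S,3S)-3-(but-2-yn-1-yl)-4-methylpentane-1,2,4-triol
Conditions: MeMgBr (4.5 equiv), THF, −20 → 20 °C; aq. NH4Cl
Reagents that add atoms: methylmagnesium bromide, C[Mg]Br
Why: Double Grignard addition to the lactone carbonyl after deprotonation of the hydroxyl opens the ring to the tertiary carbinol C11; the second addition is faster than enolisation of the intermediate methyl ketone, so C7 should be kept.

Step 3
Reactants: 5 (2S,3S)-3-(but-2-yn-1-yl)-4-methylpentane-1,2,4-triol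
Product: 7 (3S)-2-methyl-3-[(2S)-oxiran-2-yl]hept-5-yn-2-ol, via primary monotosylate 6 (not isolated)
Conditions: TsCl (1.05 equiv), Bu2SnO (2 mol %), Et3N, CH2Cl2, 0 °C; then K2CO3, MeOH, 0 → 20 °C
Reagents that add atoms: none
Why: Bu2SnO-catalysed sulfonylation picks the primary hydroxyl of the 1,2-diol through its stannylene acetal, and under carbonate in methanol the neighbouring secondary alkoxide should close the oxirane by 3-exo-tet Williamson displacement faster than the hindered, less acidic tertiary hydroxyl can attack; the C8–O bond is untouched, so C8 keeps its configuration.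

Step 4
Reactants: 7 (3S)-2-methyl-3-[(2S)-oxiran-2-yl]hept-5-yn-2-ol; 8 3-methoxyprop-1-yne (methyl propargyl ether)
Product: 10 (3S,4R)-3-(but-2-yn-1-yl)-8-methoxy-2-methyloct-6-yne-2,4-diol, via lithium methoxypropynide 9 (not isolated)
Conditions: 8 (3.2 equiv), nBuLi (3.0 equiv), THF, −78 °C; BF3·OEt2 (2.0 equiv); then 7, −78 °C; aq. NH4Cl
Reagents that add atoms: none
Why: Yamaguchi–Hirao alkynylation: the BF3-activated terminal epoxide is opened by the lithium acetylide at the unsubstituted carbon C9 at −78 °C, with the tertiary hydroxyl held as its lithium alkoxide by one extra equivalent of 9, and C8 is not involved.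

Step 5
Reactants: 10 (3S,4R)-3-(but-2-yn-1-yl)-8-methoxy-2-methyloct-6-yne-2,4-diol
Product: 11 (5S,6R)-5-(but-2-yn-1-yl)-6-(4-methoxybut-2-yn-1-yl)-2,2,4,4-tetramethyl-1,3-dioxane
Conditions: 2-methoxypropene (3 equiv), PPTS (5 mol %), CH2Cl2, 0 → 20 °C
Reagents that add atoms: 2-methoxypropene, COC(C)=C
Why: Acid-catalysed acetonide formation with an enol ether (kinetic transketalisation) should close the six-membered ring over the secondary/tertiary 1,3-diol, the same ring type as the known acetonide of 2-methylpentane-2,4-diol, and it places the two unsaturated arms cis on the dioxane.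

Step 6
Reactants: 11 (5S,6R)-5-(but-2-yn-1-yl)-6-(4-methoxybut-2-yn-1-yl)-2,2,4,4-tetramethyl-1,3-dioxane
Product: 12 (5S,6R)-5-(but-2-yn-1-yl)-2,2,4,4-tetramethyl-6-(2-methylbuta-2,3-dien-1-yl)-1,3-dioxane
Conditions: MeMgBr (3 equiv), CuBr (10 mol %), PBu3 (20 mol %), Et2O, 0 → 20 °C
Reagents that add atoms: methylmagnesium bromide, C[Mg]Br
Why: Copper-catalysed SN2' substitution of a primary propargylic methyl ether by a Grignard reagent: the methylcopper species adds to the alkyne carbon remote from the leaving group (C10) and methoxide leaves, which gives the 1,1-disubstituted terminal allene, while the unactivated but-2-ynyl group and the acetonide are inert.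

Step 7
Reactants: 12 (5S,6R)-5-(but-2-yn-1-yl)-2,2,4,4-tetramethyl-6-(2-methylbuta-2,3-dien-1-yl)-1,3-dioxane
Product: 13 (7S,8R)-8,11-(isopropylidenedioxy)guaia-1(10),4-dien-3-one
Conditions: [Rh(CO)2Cl]2 (5 mol %), CO (1 atm), toluene (0.02 M), 90 °C
Reagents that add atoms: carbon monoxide, [C-]#[O+]
Why: Monovalent rhodium binds the C4≡C5 alkyne and the terminal C1=C2 bond of the allene and couples them oxidatively (C1–C5 bond) to a trivalent rhodacyclopentene that already contains the seven-membered ring C1–C5–C6–C7–C8–C9–C10; CO then inserts and C–C reductive elimination closes C2–C3/C3–C4 and returns the catalyst. The closest known reaction is the rhodium-catalysed allenic Pauson–Khand reaction of allenynes with a four-atom tether, which gives 4-alkylidenecyclopentenones fused to seven-membered rings. The seven-membered ring thus closes by metallacycle formation across the C6–C9 tether (exo with respect to the alkyne, onto the central allene carbon), and the cyclopentenone closes by migratory CO insertion followed by reductive elimination. No stereocentre is created, and C7 and C8 are spectators. The step needs the distal rather than the proximal allene bond and carbonylation rather than Alder-ene cycloisomerisation: the rhodium carbonyl chloride catalyst and the fully substituted, methyl-bearing proximal carbon C10 steer the metal to the terminal bond, the CO atmosphere should intercept the metallacycle before β-hydride loss, and the cis-disposed arms on the dioxane hold alkyne and allene within reach.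

Step 8
Reactants: 13 (7S,8R)-8,11-(isopropylidenedioxy)guaia-1(10),4-dien-3-one
Product: 14 (1S,7S,8R,10S)-8,11-(isopropylidenedioxy)guai-4-en-3-one (H1, H7, H8 and H10 all on one face)
Conditions: H2 (1 atm), 10% Pd/C, EtOAc, 20 °C
Reagents that add atoms: none
Why: Heterogeneous catalytic hydrogenation should add H2 syn to the γ,δ-alkene of the linear dienone from the face that carries H7 and H8, anti to the cis-fused dioxane, which sets C10 (S) with its methyl cis to O8 and leaves the tetrasubstituted, electron-poor cyclopentenone alkene.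

Step 9
Reactants: 14 (1S,7S,8R,10S)-8,11-(isopropylidenedioxy)guai-4-en-3-one
Product: 15 (1R,7S,8R,10S)-8,11-(isopropylidenedioxy)guai-4-en-3-one
Conditions: NaOMe (0.3 equiv), MeOH, 25 °C
Reagents that add atoms: none
Why: Base-mediated vinylogous epimerisation: reversible γ-deprotonation at C1 gives the extended dienolate, and reprotonation should collect the epimer with C2 trans to the C10 methyl (the arrangement of the natural ketone), no other stereocentre being acidic.

Step 10
Reactants: 15 (1R,7S,8R,10S)-8,11-(isopropylidenedioxy)guai-4-en-3-one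
Product: 16 (1R,7S,8R,10S)-8,11-dihydroxyguai-4-en-3-one
Conditions: AcOH/H2O (4:1), THF, 40 °C
Reagents that add atoms: none
Why: Acid-catalysed acetal hydrolysis; the strained tetramethyldioxane should hydrolyse under conditions mild enough to spare the tertiary alcohol and the enone.

Step 11
Reactants: 16 (1R,7S,8R,10S)-8,11-dihydroxyguai-4-en-3-one
Product: 17 (1R,7S,8R,10S)-11-hydroxy-8-(propanoyloxy)guai-4-en-3-one
Conditions: (EtCO)2O (1.5 equiv), pyridine, DMAP (5 mol %), CH2Cl2, 0 → 20 °C
Reagents that add atoms: propanoic anhydride, CCC(=O)OC(=O)CC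
Why: DMAP-catalysed acylation with an anhydride is far faster at the secondary C8 hydroxyl than at the tertiary C11 hydroxyl, so the propanoate should go on selectively.

Step 12
Reactants: 17 (1R,7S,8R,10S)-11-hydroxy-8-(propanoyloxy)guai-4-en-3-one
Product: 18 (1R,7S,8R,10S)-11-acetoxy-8-(propanoyloxy)guai-4-en-3-one
Conditions: Ac2O (5 equiv), DMAP (1 equiv), Et3N, CH2Cl2, 40 °C
Reagents that add atoms: acetic anhydride, CC(=O)OC(C)=O
Why: Steglich-type DMAP-catalysed acetylation with excess anhydride and gentle heating esterifies hindered tertiary alcohols, and the ketone and propanoate do not react.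

**Compound list**

1 | (S)-3-hydroxy-γ-butyrolactone [(4S)-4-hydroxyoxolan-2-one] | O=C1C[C@H](O)CO1 | starting material
2 | 1-bromobut-2-yne | CC#CCBr | starting material
3 | dilithium (S)-4-oxido-4,5-dihydrofuran-2-olate (dianion of 1) | [Li+].[Li+].[O-]C1=C[C@H]([O-])CO1 | intermediate (not isolated)
4 | (3S,4S)-3-(but-2-yn-1-yl)-4-hydroxyoxolan-2-one | O=C1[C@@H](CC#CC)[C@H](O)CO1 | intermediate
5 | (2S,3S)-3-(but-2-yn-1-yl)-4-methylpentane-1,2,4-triol | CC#CC[C@H](C(C)(C)O)[C@H](O)CO | intermediate
6 | (2S,3S)-3-(but-2-yn-1-yl)-2,4-dihydroxy-4-methylpentyl 4-methylbenzenesulfonate | CC#CC[C@H](C(C)(C)O)[C@H](O)COS(=O)(=O)c1ccc(C)cc1 | intermediate (not isolated)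
7 | (3S)-2-methyl-3-[(2S)-oxiran-2-yl]hept-5-yn-2-ol | CC#CC[C@H](C(C)(C)O)[C@H]1CO1 | intermediate
8 | 3-methoxyprop-1-yne (methyl propargyl ether) | C#CCOC | starting material
9 | lithium 3-methoxyprop-1-yn-1-ide | [Li+].[C-]#CCOC | intermediate (not isolated)
10 | (3S,4R)-3-(but-2-yn-1-yl)-8-methoxy-2-methyloct-6-yne-2,4-diol | CC#CC[C@H](C(C)(C)O)[C@H](O)CC#CCOC | intermediate
11 | (5S,6R)-5-(but-2-yn-1-yl)-6-(4-methoxybut-2-yn-1-yl)-2,2,4,4-tetramethyl-1,3-dioxane | CC#CC[C@H]1[C@@H](CC#CCOC)OC(C)(C)OC1(C)C | intermediate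
12 | (5S,6R)-5-(but-2-yn-1-yl)-2,2,4,4-tetramethyl-6-(2-methylbuta-2,3-dien-1-yl)-1,3-dioxane (allenyne) | CC#CC[C@H]1[C@@H](CC(C)=C=C)OC(C)(C)OC1(C)C | intermediate
13 | (7S,8R)-8,11-(isopropylidenedioxy)guaia-1(10),4-dien-3-one | O=C1CC2=C(C)C[C@H]3OC(C)(C)OC(C)(C)[C@H]3CC2=C1C | intermediate
14 | (1S,7S,8R,10S)-8,11-(isopropylidenedioxy)guai-4-en-3-one | CC1(C)O[C@@H]2C[C@H](C)[C@@H]3CC(=O)C(C)=C3C[C@@H]2C(C)(C)O1 | intermediate
15 | (1R,7S,8R,10S)-8,11-(isopropylidenedioxy)guai-4-en-3-one | CC1(C)O[C@@H]2C[C@H](C)[C@H]3CC(=O)C(C)=C3C[C@@H]2C(C)(C)O1 | intermediate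
16 | (1R,7S,8R,10S)-8,11-dihydroxyguai-4-en-3-one | O[C@@H]1C[C@H](C)[C@H]2CC(=O)C(C)=C2C[C@@H]1C(C)(C)O | intermediate
17 | (1R,7S,8R,10S)-11-hydroxy-8-(propanoyloxy)guai-4-en-3-one | CCC(=O)O[C@@H]1C[C@H](C)[C@H]2CC(=O)C(C)=C2C[C@@H]1C(C)(C)O | intermediate
18 | (1R,7S,8R,10S)-11-acetoxy-8-(propanoyloxy)guai-4-en-3-one | CCC(=O)O[C@@H]1C[C@H](C)[C@H]2CC(=O)C(C)=C2C[C@@H]1C(C)(C)OC(C)=O | target

**Step count and risks**

Total steps: 12. Longest linear sequence: 12 steps (1 → 18).

Steps most likely to fail:

1. Step 8. Hydrogen may add slowly or without face discrimination to the tetrasubstituted C1=C10 bond, or reduction may run on into the cyclopentenone alkene. The fallback replaces surface hydrogenation by electron-transfer 1,6-reduction, the classical outcome for linear dienones. It sets out from 13: Li in NH3/THF with tBuOH (1 equiv) at −78 °C should protonate the dienyl anion at C10 from the open face, and NH4Cl then quenches the dienolate. The crude mixture of double-bond isomers is treated with NaOMe in MeOH as in step 9, so that conjugation and the C1 configuration are settled together. The route is rejoined at 15. This fallback makes no compound outside the list (F0).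

2. Step 9. The equilibrium at C1 of the dioxane-fused ketone may not lie on the side of the needed epimer, or part of the material may stay deconjugated. The fallback moves the equilibration to the natural substitution pattern, where the ring is no longer constrained by the dioxane. It sets out from 14: aqueous AcOH as in step 10 gives the C1-epimeric diol, (1S,7S,8R,10S)-8,11-dihydroxyguai-4-en-3-one F1. Propanoylation as in step 11 gives (1S,7S,8R,10S)-11-hydroxy-8-(propanoyloxy)guai-4-en-3-one F2. Acetylation as in step 12 gives the C1 epimer of the target, (1S,7S,8R,10S)-11-acetoxy-8-(propanoyloxy)guai-4-en-3-one F3. F3 is then equilibrated with DBU in toluene at 60 °C, which leaves the esters alone, and the epimers are separated. The route is rejoined at 18.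

3. Step 6. Methoxide is a poor leaving group, so copper turnover may be slow, or methyl may attack the CH2 carbon directly and give the pent-2-ynyl isomer instead of the allene. The fallback uses a sulfonate leaving group and sets out from 7.
   - Epoxide 7 is opened under the step 4 conditions with the lithium acetylide of tert-butyldimethyl(prop-2-yn-1-yloxy)silane to give (3S,4R)-3-(but-2-yn-1-yl)-8-[(tert-butyldimethylsilyl)oxy]-2-methyloct-6-yne-2,4-diol F4.
   - 2-Methoxypropene/PPTS closes the dioxane to give tert-butyl({4-[(4R,5S)-5-(but-2-yn-1-yl)-2,2,6,6-tetramethyl-1,3-dioxan-4-yl]but-2-yn-1-yl}oxy)dimethylsilane F5.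
   - Bu4NF in THF frees 4-[(4R,5S)-5-(but-2-yn-1-yl)-2,2,6,6-tetramethyl-1,3-dioxan-4-yl]but-2-yn-1-ol F6.
   - MsCl/Et3N at −20 °C gives 4-[(4R,5S)-5-(but-2-yn-1-yl)-2,2,6,6-tetramethyl-1,3-dioxan-4-yl]but-2-yn-1-yl methanesulfonate F7.
   - MeMgBr with CuBr·SMe2 and LiBr in THF (−78 → 0 °C) then effects the SN2' methylation, and the route is rejoined at 12.

**Further compounds**

F0 | step 8 | none | none
F1 | step 9 | (1S,7S,8R,10S)-8,11-dihydroxyguai-4-en-3-one | O[C@@H]1C[C@H](C)[C@@H]2CC(=O)C(C)=C2C[C@@H]1C(C)(C)O
F2 | step 9 | (1S,7S,8R,10S)-11-hydroxy-8-(propanoyloxy)guai-4-en-3-one | CCC(=O)O[C@@H]1C[C@H](C)[C@@H]2CC(=O)C(C)=C2C[C@@H]1C(C)(C)O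
F3 | step 9 | (1S,7S,8R,10S)-11-acetoxy-8-(propanoyloxy)guai-4-en-3-one | CCC(=O)O[C@@H]1C[C@H](C)[C@@H]2CC(=O)C(C)=C2C[C@@H]1C(C)(C)OC(C)=O
F4 | step 6 | (3S,4R)-3-(but-2-yn-1-yl)-8-[(tert-butyldimethylsilyl)oxy]-2-methyloct-6-yne-2,4-diol | CC#CC[C@H](C(C)(C)O)[C@H](O)CC#CCO[Si](C)(C)C(C)(C)C
F5 | step 6 | tert-butyl({4-[(4R,5S)-5-(but-2-yn-1-yl)-2,2,6,6-tetramethyl-1,3-dioxan-4-yl]but-2-yn-1-yl}oxy)dimethylsilane | CC#CC[C@H]1[C@@H](CC#CCO[Si](C)(C)C(C)(C)C)OC(C)(C)OC1(C)C
F6 | step 6 | 4-[(4R,5S)-5-(but-2-yn-1-yl)-2,2,6,6-tetramethyl-1,3-dioxan-4-yl]but-2-yn-1-ol | CC#CC[C@H]1[C@@H](CC#CCO)OC(C)(C)OC1(C)C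
F7 | step 6 | 4-[(4R,5S)-5-(but-2-yn-1-yl)-2,2,6,6-tetramethyl-1,3-dioxan-4-yl]but-2-yn-1-yl methanesulfonate | CC#CC[C@H]1[C@@H](CC#CCOS(C)(=O)=O)OC(C)(C)OC1(C)C
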